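## Structural features

The target 20 (dicitrinone I) is made of two bicyclic halves joined only by one methylene carbon (C9), which links C7 of one half to C7 of the other; isochroman numbering (C1, O2, C3, C4, C4a, C5–C8, C8a) is used for each half. In each half a fully substituted six-membered carbocycle (C5 methyl, C6 oxygen, C7 bridge, C8 oxygen, C8a–C1, C4a–C4) is fused to a six-membered oxygen ring. The only stereocentres, C3 (R, oxygen-bearing) and C4 (S, benzylic), are adjacent, each carries a methyl group, the methyl groups are trans, and both halves have the same configuration, so one 1,2-diad made once serves four centres. The halves differ only at C1: one is a resorcinol-type isochroman (C1H2), the other a quinone methide (C1H=C8a, C8=O, C6–OH), one oxidation level higher. The quinone methide is the fragile group (electrophilic at C1 towards hydride and water); the free resorcinol and the diarylmethane CH2 are sensitive to oxidants, and C4 is at risk wherever a dienol can extend from the ring to C4. The real difficulties are the hexasubstituted ring carrying the branched chiral chain at C4a next to the C5 methyl group, and telling two otherwise identical halves apart at the end. The key step uses the oxygenation pattern: C6 and C8 are 1,3-related with C7 between them, C8a carries C1 at the carboxyl level and C4a carries the stereodiad. At the cyclohexane-1,3-dione level C8–C8a–C1 is therefore a malonate, C5–C6–C7 a methyl ketone unit and C4a an enone β-carbon, so the carbocycle and the lactone ring (O2–C1) can be closed from an acyclic hydroxy enone in one operation.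

## Logic of the disconnections

20 ⇒ 18 (through 19). No skeletal bond is cut; C1 of the reduced half is raised to the lactol level and the quinone methide is hydrated. The reason is that the halves of 20 differ by two electrons at one carbon. The gain is that every earlier intermediate is constitutionally symmetric and comes from one monomer. The demand is that the forward step delivers one hydride to one of two equivalent oxocarbenium centres; there is no intrinsic bias, so the reductant must be limiting and the outcome is statistical.

18 ⇒ 17. The two C1–H bonds are removed (lactol to lactone). C1 at the carboxyl level is what 9 delivers, and the lactone keeps O2 acylated through the synthesis. The demand is a partial reduction of two lactones in the presence of four acidic phenols that stops at the lactol.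

17 ⇒ 14 + 14 + 15. Both C7–C9 bonds are cut. C7 is the only unsubstituted ring carbon of 14 and lies between two hydroxyl groups, so it is the natural site for a one-carbon electrophile. The gain is a halving of the molecule to a single monomer. The demand is that C7 is nucleophilic enough despite the lactone carbonyl and that the intermediate 16 is captured by a second 14; 15 must be limiting.

14 ⇒ 12. Two hydrogens are added back to the arene (retro-dehydrogenation). At this level C6 and C8 are ketone carbons and the ring can be made by enolate chemistry; the sp3 centres C4a, C5 and C8a of 12 need no control. The demand is a single desaturation that spares C4 and does not go on to substitute C7.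

12 ⇒ 8 + 9 (key disconnection). C4a–C8a, C7–C8 and O2–C1 are cut; each is a natural polar bond (conjugate addition, Claisen condensation, acyl transfer). 9 supplies C8, C8a and C1, and 8 supplies everything else including the stereodiad. The gain is two rings and three bonds in one step from an acyclic precursor with only two stereocentres. The demand is that addition to a trisubstituted, γ-branched enone precedes base-induced loss of the C5 configuration of 8 or cleavage of its C5–C6 bond, and that the Claisen step uses the methyl terminus.

8 ⇒ 7 ⇒ 5 + 6. The C3=C4 double bond of 8 (later C5–C4a) is cut by carbonyl olefination after masking the hydroxyl. 5 carries both stereocentres and 6 is a commercial four-carbon unit. The demand is an olefination that does not epimerise the α-centre of 5, and removal of the silyl group without generating an alkoxide.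

5 ⇒ 4 ⇒ 3 ⇒ 1. The C2–CH3 bond of 3 (the future C4 methyl) is cut. A hydroxyl-directed enolate alkylation sets the anti diad from the single chiral-pool centre of 1. The demand is anti selectivity from the chelated dianion 2 and an ester-to-aldehyde reduction that stops at the aldehyde.

## Other disconnections considered

Alternative 1: The cut is at C4a–C4 and C4–C3 in both halves, so the whole C3/C4 chain is grown from a preformed diarylmethane. In the forward sense the bis(arylboronic ester) A1 would be homologated twice in each arm with a configurationally defined α-lithiated ethyl carbamate (chiral diamine complex). Each boronate complex undergoes a stereospecific 1,2-metallate shift, the first making C4a–C4 and the second C4–C3, to give the bis(secondary boronic ester) A2 with boron where O2 will be.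
- In its favour: all four stereocentres are under reagent control and independent of the chiral pool, so either enantiomer or the cis diad would be equally accessible. On this point it is better than the chosen plan, which depends on the anti preference of one alkylation. It is two-directional like the chosen plan, which makes the two equal on that count.
- Against it: four metallate shifts are needed on one molecule, each at an aryl–boron centre flanked by the C5 methyl group; ortho substitution slows boronate formation and can make it reversible at the benzylic stage. A2 still lacks O2 and C1, so C–B oxidation, introduction of C1 at C8a and cleavage of four aryl methyl ethers next to benzylic ethers would follow. Both halves would then sit at the C1H2 level, so one half would need a benzylic oxidation in competition with the bridging CH2.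
- Comparison: structurally it takes the arenes ready-made and builds the chain, whereas the chosen plan takes the chain ready-made and builds the rings. Mechanistically it needs four cryogenic, stoichiometric chiral-reagent events against one substrate-controlled alkylation and an annulation driven by a stable enolate. In step economy the chosen plan should be shorter after the key step, because it arrives at the lactone level from which both final oxidation states are reached by reduction.

Alternative 2: The cut is at C7–C8, C5–C6 and C8–C8a of one carbocycle, which is built last and directly onto C9. In the forward sense irradiation of the diazo ketone A3 would give a vinylketene by Wolff rearrangement. This adds to the siloxyalkyne A4 in a [2+2] reaction, and four-electron ring opening of the cyclobutenone followed by six-electron closure gives the phenol A5.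
- In its favour: it is convergent and the mechanism fixes the position of every ring substituent. The two halves of A5 are differently protected (free C8 hydroxyl and silyl ether on the new ring, acetals on the other), so the adjustment at C1 could be directed to one half. On this point it is better than the chosen plan, whose last step is statistical. The neutral pericyclic cascade also poses no base-mediated risk to C4, which makes it at least equal there.
- Against it: A4 already contains a complete isochroman half, which must come from some other ring synthesis, so the method solves half of the structural problem. A3 needs the diad inside a dihydropyran and a diazo transfer. Both C1 positions of A5 are at the CH2 level, so an oxidation of one benzylic ether next to the diarylmethane CH2 and three deprotections would still follow.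
- Comparison: regiocontrol of the hexasubstituted ring is equal. In step economy and handling (diazo compound, photolysis, two advanced fragments, more protecting groups) the chosen plan should be clearly shorter and simpler, since it makes both halves from one monomer.

Alternative 3: The cut is at C5–C4a and C8–C8a in both halves, so both arene rings come from acyclic components with the bridge in place. In the forward sense the bis-diene A6 and two molecules of the ynoate A7 would undergo thermal [4+2] cycloaddition; loss of the acetal alkoxy group and of the silyl groups from the ring oxygens then aromatises both rings to A8, with C1 present as an ester next to the side chain.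
- In its favour: the rings appear directly at the aromatic oxidation level, no stereoisomer mixtures arise, and the bridge is set at a 1,3-dicarbonyl stage. After desilylation and lactonisation A8 would converge on 17. On paper it is at least the equal of the chosen plan in step economy and better in redox economy.
- Against it: each cycloaddition must create a hexasubstituted benzene by joining a methyl-bearing diene terminus to the β-carbon of an alkynoate that carries a secondary alkyl branch, and it must do so twice on one molecule. A6 contains four silyl enol ether units with fully substituted ketene acetal carbons, which are hard to prepare and hydrolytically labile, and dienes substituted at the central carbon reach the reactive conformation poorly. The same statistical last step would remain.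
- Comparison: the chosen plan forms the most hindered bond (C4a–C8a) by reversible addition of a small stabilised anion to a carbon that becomes sp3, pulled forward by a later irreversible Claisen step. That should tolerate crowding better than a concerted cycloaddition, at the price of one extra oxidation step.

Key step: step 6

Remark on the chemistry: the quinone methide half of 20 is treated as one compound with its 6-oxo/8-hydroxy tautomer, and 15 is used as its commercial aqueous solution. The (5S,6R) diad of 8 was checked atom by atom against C4 (S) and C3 (R) of 20; it corresponds to the anti (2R,3R) ester 3, the descriptor at the methyl-bearing carbon changing only because the substituent priorities change.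

## Steps

Step 1
Reactants: 1 methyl (R)-3-hydroxybutanoate
Product: 3 methyl (2R,3R)-3-hydroxy-2-methylbutanoate, via dilithium alkoxide enolate 2 (not isolated)
Conditions: LiN(iPr)2 (2.2 equiv), THF, −78 → −20 °C; MeI, DMPU, −78 → 0 °C; aq. NH4Cl
Reagents that add atoms: iodomethane, CI
Why: Fráter–Seebach alkylation: the dianion 2 is a rigid lithium chelate (enolate oxygen cis to C3) and iodomethane should approach the enolate face opposite the C3 methyl group, setting the new C2 centre anti to the hydroxyl as (2R,3R); the carbinol centre is untouched and any minor syn isomer would be removed by chromatography here or at 4.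

Step 2
Reactants: 3 methyl (2R,3R)-3-hydroxy-2-methylbutanoate
Product: 4 methyl (2R,3R)-3-[(tert-butyldimethylsilyl)oxy]-2-methylbutanoate
Conditions: TBSCl, imidazole, DMF, rt
Reagents that add atoms: tert-butyldimethylsilyl chloride, CC(C)(C)[Si](C)(C)Cl
Why: Standard imidazole-mediated silylation of a secondary alcohol; the ether keeps the hydroxyl from consuming hydride and from forming hemiacetals with the aldehyde of the next step, and no stereocentre is involved.

Step 3
Reactants: 4 methyl (2R,3R)-3-[(tert-butyldimethylsilyl)oxy]-2-methylbutanoate
Product: 5 (2R,3R)-3-[(tert-butyldimethylsilyl)oxy]-2-methylbutanal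
Conditions: iBu2AlH (1.05 equiv), CH2Cl2, −78 °C; MeOH, then aq. KNaC4H4O6
Reagents that add atoms: none
Why: Partial ester reduction: the tetrahedral aluminium hemiacetal should persist at −78 °C and release the aldehyde only on work-up, and the non-basic work-up leaves the α-centre intact; 5 is used without storage.

Step 4
Reactants: 5 (2R,3R)-3-[(tert-butyldimethylsilyl)oxy]-2-methylbutanal; 6 diethyl (3-oxobutan-2-yl)phosphonate
Product: 7 (3E,5S,6R)-6-[(tert-butyldimethylsilyl)oxy]-3,5-dimethylhept-3-en-2-one
Conditions: Ba(OH)2 (0.7 equiv), THF/H2O (40:1), rt
Reagents that add atoms: none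
Why: Horner–Wadsworth–Emmons olefination with a stabilised α-methyl β-keto phosphonate, which should give the E trisubstituted enone (acetyl trans to the chain) by reversible addition and elimination; Ba(OH)2 is mild enough not to enolise the α-branched aldehyde, so the diad is carried through.

Step 5
Reactants: 7 (3E,5S,6R)-6-[(tert-butyldimethylsilyl)oxy]-3,5-dimethylhept-3-en-2-one
Product: 8 (3E,5S,6R)-6-hydroxy-3,5-dimethylhept-3-en-2-one
Conditions: HF·pyridine, pyridine, THF, 0 °C → rt
Reagents that add atoms: none
Why: Fluoride-mediated Si–O cleavage on the acidic side of neutral, so no alkoxide is formed that could trigger retro-aldol cleavage or γ-epimerisation of this vinylogous aldol; the E geometry keeps the hydroxyl away from the ketone.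

Step 6
Reactants: 8 (3E,5S,6R)-6-hydroxy-3,5-dimethylhept-3-en-2-one; 9 dimethyl malonate
Product: 12 (3R,4S)-3,4,5-trimethyl-4,4a,5,8a-tetrahydro-1H-isochromene-1,6,8(3H,7H)-trione, via Michael adduct 10 (not isolated), via keto lactone ester 11 (not isolated)
Conditions: 9 (1.5 equiv), NaOCH3 (1.2 equiv), MeOH, 0 °C → rt; then NaOCH3 (1.5 equiv), reflux; aq. HCl (pH 2)
Reagents that add atoms: none
Why: Sodium dimethyl malonate adds to the enone β-carbon (C4a–C8a) to give 10, the C3 hydroxyl transesterifies onto one ester to give δ-lactone 11 (O2–C1), and with more methoxide at reflux the methyl ketone enolate attacks the remaining ester (C7–C8, Claisen), the stable enolate of 12 pulling all the reversible steps forward. The closest known reaction is the malonate–enone synthesis of 5-substituted cyclohexane-1,3-diones, here with lactone closure of a δ-hydroxy ester in the same pot. Both rings close by 6-exo-trig attack on an ester carbonyl, the lactone through oxygen and the carbocycle through the C7 enolate carbon. No new stereocentre needs control: C4a, C5 and C8a form as mixtures and become sp2 in step 7, while C3 and C4 are spectators because transesterification breaks the acyl–oxygen bond, not the C3–O bond. The selectivity needed is conjugate addition before γ-deprotonation or alkoxide fragmentation of 8; it is secured by keeping 9 in excess over methoxide in the first stage, so that the malonate anion is essentially the only base present, and once addition has occurred C4 is no longer vinylogously acidic. The Claisen regiochemistry is fixed by ring size, since only the methyl terminus reaches an ester through a six-membered ring. Acidic work-up should re-close any ring-opened hydroxy ester, and 12 is expected as an enolised mixture of ring-fusion and C5 isomers.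

Step 7
Reactants: 12 (3R,4S)-3,4,5-trimethyl-4,4a,5,8a-tetrahydro-1H-isochromene-1,6,8(3H,7H)-trione
Product: 14 (3R,4S)-6,8-dihydroxy-3,4,5-trimethylisochroman-1-one, via 7-bromo trione 13 (not isolated)
Conditions: Br2 (1.0 equiv), DMF, 0 °C; then 80 °C
Reagents that add atoms: none
Why: Halogenation–dehydrohalogenation aromatisation as known for 6-alkyl-2,4-dioxocyclohexanecarboxylates: the enol is brominated at C7 to give 13, acid-mediated bromine transfer and loss of HBr on heating introduce the missing unsaturation, and tautomerisation gives the resorcinol; one equivalent of bromine is meant to avoid substitution at C7 of the product, and the isomer mixture of 12 converges on a single compound with C3 and C4 untouched.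

Step 8
Reactants: 14 (3R,4S)-6,8-dihydroxy-3,4,5-trimethylisochroman-1-one (two equivalents); 15 formaldehyde
Product: 17 7,7'-methylenebis[(3R,4S)-6,8-dihydroxy-3,4,5-trimethylisochroman-1-one], via 7-hydroxymethyl lactone 16 (not isolated)
Conditions: 15 (37 % aq., 0.5 equiv), H2SO4 (cat.), AcOH, 50 °C
Reagents that add atoms: none
Why: Acid-catalysed phenol–formaldehyde (Baeyer diarylmethane) condensation of the kind that gives methylenedisalicylic acid: C7 is the only free ring position, ortho to both hydroxyl groups and meta to the lactone carbonyl, so hydroxymethylation gives 16, whose benzylic cation is captured by a second 14; the product has no free ring position, so the reaction should stop at the dimer.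

Step 9
Reactants: 17 7,7'-methylenebis[(3R,4S)-6,8-dihydroxy-3,4,5-trimethylisochroman-1-one]
Product: 18 7,7'-methylenebis[(3R,4S)-3,4,5-trimethylisochromane-1,6,8-triol]
Conditions: iBu2AlH (9 equiv), THF/CH2Cl2, −78 °C; aq. KNaC4H4O6 (pH 7)
Reagents that add atoms: none
Why: Lactone-to-lactol reduction: four equivalents of hydride are consumed by the phenols and the remainder should reduce each lactone to an aluminium lactolate that is stable at −78 °C and gives the lactol on neutral work-up; the new C1 centres form as a mixture that is erased in step 10, and partial dehydration of 18 towards 19 on handling is harmless for the same reason.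

Step 10
Reactants: 18 7,7'-methylenebis[(3R,4S)-3,4,5-trimethylisochromane-1,6,8-triol]
Product: 20 (3R,4S)-7-{[(3R,4S)-6,8-dihydroxy-3,4,5-trimethylisochroman-7-yl]methyl}-6-hydroxy-3,4,5-trimethyl-3,4-dihydro-8H-isochromen-8-one, via bis(quinone methide) 19 (not isolated)
Conditions: CF3CO2H (20 equiv), CH2Cl2, 0 °C; then Et3SiH (1.0 equiv, slow addition), −40 → 0 °C; aq. NaHCO3
Reagents that add atoms: none
Why: Ionic hydrogenation of a lactol: the acid ionises both lactols to oxocarbenium ions (protonated 19), one hydride from Et3SiH converts one C1 into CH2, and the other half loses a proton on neutralisation to give the quinone methide. The halves are equivalent, so the selectivity is statistical and by probability no more than about half of the material can be 20 in one pass; unreduced 19 would be returned to the same conditions.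

## Compound list

1 | methyl (R)-3-hydroxybutanoate | C[C@@H](O)CC(=O)OC | starting material
2 | dilithium (1E,3R)-1-methoxybut-1-ene-1,3-diolate | [Li+].[Li+].C[C@@H]([O-])/C=C(\[O-])OC | intermediate (not isolated)
3 | methyl (2R,3R)-3-hydroxy-2-methylbutanoate | COC(=O)[C@H](C)[C@@H](C)O | intermediate
4 | methyl (2R,3R)-3-[(tert-butyldimethylsilyl)oxy]-2-methylbutanoate | COC(=O)[C@H](C)[C@@H](C)O[Si](C)(C)C(C)(C)C | intermediate
5 | (2R,3R)-3-[(tert-butyldimethylsilyl)oxy]-2-methylbutanal | O=C[C@H](C)[C@@H](C)O[Si](C)(C)C(C)(C)C | intermediate
6 | diethyl (3-oxobutan-2-yl)phosphonate | CCOP(=O)(OCC)C(C)C(C)=O | starting material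
7 | (3E,5S,6R)-6-[(tert-butyldimethylsilyl)oxy]-3,5-dimethylhept-3-en-2-one | CC(=O)/C(C)=C/[C@H](C)[C@@H](C)O[Si](C)(C)C(C)(C)C | intermediate
8 | (3E,5S,6R)-6-hydroxy-3,5-dimethylhept-3-en-2-one | CC(=O)/C(C)=C/[C@H](C)[C@@H](C)O | intermediate
9 | dimethyl malonate | COC(=O)CC(=O)OC | starting material
10 | dimethyl 2-[(5S,6R)-6-hydroxy-3,5-dimethyl-2-oxoheptan-4-yl]propanedioate (mixture at C3 and C4 of the chain) | CC(=O)C(C)C(C(C(=O)OC)C(=O)OC)[C@H](C)[C@@H](C)O | intermediate (not isolated)
11 | methyl (5S,6R)-5,6-dimethyl-2-oxo-4-(3-oxobutan-2-yl)oxane-3-carboxylate (mixture at the other centres) | CC(=O)C(C)C1C(C(=O)OC)C(=O)O[C@H](C)[C@H]1C | intermediate (not isolated)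
12 | (3R,4S)-3,4,5-trimethyl-4,4a,5,8a-tetrahydro-1H-isochromene-1,6,8(3H,7H)-trione (enolised; mixture at C4a, C5, C8a) | CC1C(=O)CC(=O)C2C1[C@H](C)[C@@H](C)OC2=O | intermediate
13 | (3R,4S)-7-bromo-3,4,5-trimethyl-4,4a,5,8a-tetrahydro-1H-isochromene-1,6,8(3H,7H)-trione | CC1C(=O)C(Br)C(=O)C2C1[C@H](C)[C@@H](C)OC2=O | intermediate (not isolated)
14 | (3R,4S)-6,8-dihydroxy-3,4,5-trimethylisochroman-1-one | Cc1c(O)cc(O)c2c1[C@H](C)[C@@H](C)OC2=O | intermediate
15 | formaldehyde | C=O | starting material
16 | (3R,4S)-6,8-dihydroxy-7-(hydroxymethyl)-3,4,5-trimethylisochroman-1-one | Cc1c(O)c(CO)c(O)c2c1[C@H](C)[C@@H](C)OC2=O | intermediate (not isolated)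
17 | 7,7'-methylenebis[(3R,4S)-6,8-dihydroxy-3,4,5-trimethylisochroman-1-one] | Cc1c(O)c(Cc3c(O)c(C)c4c(c3O)C(=O)O[C@H](C)[C@H]4C)c(O)c2c1[C@H](C)[C@@H](C)OC2=O | intermediate
18 | 7,7'-methylenebis[(3R,4S)-3,4,5-trimethylisochromane-1,6,8-triol] (C1 epimers) | Cc1c(O)c(Cc3c(O)c(C)c4c(c3O)C(O)O[C@H](C)[C@H]4C)c(O)c2c1[C@H](C)[C@@H](C)OC2O | intermediate
19 | 7,7'-methylenebis[(3R,4S)-6-hydroxy-3,4,5-trimethyl-3,4-dihydro-8H-isochromen-8-one] | CC1=C2C(=CO[C@H](C)[C@H]2C)C(=O)C(CC2=C(O)C(C)=C3C(=CO[C@H](C)[C@H]3C)C2=O)=C1O | intermediate (not isolated)
20 | dicitrinone I: (3R,4S)-7-{[(3R,4S)-6,8-dihydroxy-3,4,5-trimethylisochroman-7-yl]methyl}-6-hydroxy-3,4,5-trimethyl-3,4-dihydro-8H-isochromen-8-one | CC1=C2C(=CO[C@H](C)[C@H]2C)C(=O)C(Cc2c(O)c(C)c3c(c2O)CO[C@H](C)[C@H]3C)=C1O | target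

## Step count and least certain steps

Total step count: 10. Longest linear sequence: 10 steps (1 to 20); 6, 9 and 15 enter as purchased reagents.

Step 6 (key step). The most likely failure is that conjugate addition to the α-methyl, γ-branched enone is too slow. Unreacted 8 would then meet the methoxide needed for the Claisen stage and suffer γ-deprotonation (loss of the C5 configuration) or retro-aldol cleavage of its C5–C6 bond; the addition equilibrium may also lie on the starting-material side until the Claisen step drains it. The fallback makes the addition intramolecular. It sets out from 8, which is acylated with methyl 3-chloro-3-oxopropanoate (pyridine, CH2Cl2, 0 °C) to give methyl (2R,3S,4E)-3,5-dimethyl-6-oxohept-4-en-2-yl propanedioate F1. A mild base (Cs2CO3, MeCN, rt) should then effect a 6-exo-trig Michael closure to 11, now isolated, because the malonate C–H is far more acidic than the γ-hydrogen and no alkoxide can form. NaOCH3 in MeOH at reflux then closes the carbocycle, and the route is rejoined at 12.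

Step 10. The expected problem is the lack of discrimination between two equivalent cationic centres, which leads to reduction of both halves or of neither alongside the wanted single reduction; acid-induced exchange at the diarylmethane link is a lesser risk. The fallback removes the statistics by joining two different halves, and sets out from 14.
- One portion is reduced with iBu2AlH (−78 °C) to (3R,4S)-3,4,5-trimethylisochromane-1,6,8-triol F2 and then with excess Et3SiH and CF3CO2H to (3R,4S)-3,4,5-trimethylisochromane-6,8-diol F3.
- A second portion is hydroxymethylated with excess aqueous 15 and NaOH at 0 °C, and 16 is isolated.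
- 16 has no free ring position and can act only as the electrophile; F3 has only C7 free and is the better nucleophile. Mild acid should therefore give only the cross-product (3R,4S)-7-{[(3R,4S)-6,8-dihydroxy-3,4,5-trimethylisochroman-7-yl]methyl}-6,8-dihydroxy-3,4,5-trimethylisochroman-1-one F4.
- iBu2AlH reduction of the single lactone gives (3R,4S)-7-{[(3R,4S)-6,8-dihydroxy-3,4,5-trimethylisochroman-7-yl]methyl}-3,4,5-trimethylisochromane-1,6,8-triol F5, and acid-promoted dehydration of this lactol rejoins the route at 20.

Step 9. The risk is reduction beyond the lactol level, because an aluminium phenoxide ortho or para to C1 can assist expulsion of the lactolate oxygen and expose C1 to a second hydride. The opposite risk is incomplete reduction caused by phenoxide donation into the carbonyl and poor solubility of the polyphenoxide. The fallback masks the phenols and sets out from 17. Chloromethyl methyl ether and iPr2NEt (NaH for the chelated C8 hydroxyl if needed) give 7,7'-methylenebis[(3R,4S)-6,8-bis(methoxymethoxy)-3,4,5-trimethylisochroman-1-one] F6. iBu2AlH at −78 °C then gives 7,7'-methylenebis[(3R,4S)-6,8-bis(methoxymethoxy)-3,4,5-trimethylisochroman-1-ol] F7, and aqueous HCl in THF removes the four acetals. The route is rejoined at 18 (in equilibrium with 19), which enters step 10.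

Step 7. The likely problem is a second bromination at C7 of the newly formed resorcinol competing with dehydrobromination, so that starting material, product and ring-brominated product coexist. A lesser risk is erosion at C4 if a dienol extends from the ring towards C4 during the hot acidic stage. The fallback accepts over-bromination instead of fighting it and sets out from 12. Br2 (2.1 equiv) in AcOH at rt aromatises and brominates to (3R,4S)-7-bromo-6,8-dihydroxy-3,4,5-trimethylisochroman-1-one F8, and hydrogenolysis (H2, Pd/C, CH3CO2Na, MeOH) removes the bromine. The route is rejoined at 14.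

Step 8. The likely problem is slow substitution at the lactone-deactivated ring, so that the reaction stalls at reversible hemiformals or at the hydroxymethyl stage. The fallback moves the bridging to the dione level, where C7 is the central carbon of a 1,3-diketone and far more nucleophilic, and sets out from 12. Aqueous 15 (0.5 equiv) in EtOH/H2O at rt should give, by Knoevenagel condensation and Michael addition, 7,7'-methylenebis[(3R,4S)-3,4,5-trimethyl-4,4a,5,8a-tetrahydro-1H-isochromene-1,6,8(3H,7H)-trione] F9. Both rings are then aromatised with Br2 (2 equiv) in DMF as in step 7, at the lowest workable temperature to limit acid-induced cyclodehydration between the two dione rings. The route is rejoined at 17.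

## Further compounds

F1 | step 6 | methyl (2R,3S,4E)-3,5-dimethyl-6-oxohept-4-en-2-yl propanedioate | COC(=O)CC(=O)O[C@H](C)[C@@H](C)/C=C(\C)C(C)=O
F2 | step 10 | (3R,4S)-3,4,5-trimethylisochromane-1,6,8-triol | Cc1c(O)cc(O)c2c1[C@H](C)[C@@H](C)OC2O
F3 | step 10 | (3R,4S)-3,4,5-trimethylisochromane-6,8-diol | Cc1c(O)cc(O)c2c1[C@H](C)[C@@H](C)OC2
F4 | step 10 | (3R,4S)-7-{[(3R,4S)-6,8-dihydroxy-3,4,5-trimethylisochroman-7-yl]methyl}-6,8-dihydroxy-3,4,5-trimethylisochroman-1-one | Cc1c(O)c(Cc3c(O)c(C)c4c(c3O)CO[C@H](C)[C@H]4C)c(O)c2c1[C@H](C)[C@@H](C)OC2=O
F5 | step 10 | (3R,4S)-7-{[(3R,4S)-6,8-dihydroxy-3,4,5-trimethylisochroman-7-yl]methyl}-3,4,5-trimethylisochromane-1,6,8-triol | Cc1c(O)c(Cc3c(O)c(C)c4c(c3O)CO[C@H](C)[C@H]4C)c(O)c2c1[C@H](C)[C@@H](C)OC2O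
F6 | step 9 | 7,7'-methylenebis[(3R,4S)-6,8-bis(methoxymethoxy)-3,4,5-trimethylisochroman-1-one] | Cc1c(OCOC)c(Cc3c(OCOC)c(C)c4c(c3OCOC)C(=O)O[C@H](C)[C@H]4C)c(OCOC)c2c1[C@H](C)[C@@H](C)OC2=O
F7 | step 9 | 7,7'-methylenebis[(3R,4S)-6,8-bis(methoxymethoxy)-3,4,5-trimethylisochroman-1-ol] | Cc1c(OCOC)c(Cc3c(OCOC)c(C)c4c(c3OCOC)C(O)O[C@H](C)[C@H]4C)c(OCOC)c2c1[C@H](C)[C@@H](C)OC2O
F8 | step 7 | (3R,4S)-7-bromo-6,8-dihydroxy-3,4,5-trimethylisochroman-1-one | Cc1c(O)c(Br)c(O)c2c1[C@H](C)[C@@H](C)OC2=O
F9 | step 8 | 7,7'-methylenebis[(3R,4S)-3,4,5-trimethyl-4,4a,5,8a-tetrahydro-1H-isochromene-1,6,8(3H,7H)-trione] | CC1C(=O)C(CC3C(=O)C(C)C4C(C3=O)C(=O)O[C@H](C)[C@H]4C)C(=O)C2C1[C@H](C)[C@@H](C)OC2=O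
A1 | alternative 1 | bis[2,6-dimethoxy-3-methyl-4-(4,4,5,5-tetramethyl-1,3,2-dioxaborolan-2-yl)phenyl]methane | CC1(C)OB(OC1(C)C)c1cc(OC)c(Cc2c(OC)cc(B3OC(C)(C)C(C)(C)O3)c(C)c2OC)c(OC)c1C
A2 | alternative 1 | bis{4-[(2R,3R)-3-(4,4,5,5-tetramethyl-1,3,2-dioxaborolan-2-yl)butan-2-yl]-2,6-dimethoxy-3-methylphenyl}methane | CC1(C)OB(OC1(C)C)[C@H](C)[C@H](c1cc(OC)c(Cc2c(OC)cc([C@H](C)[C@@H](C)B3OC(C)(C)C(C)(C)O3)c(C)c2OC)c(OC)c1C)C
A3 | alternative 2 | 2-diazo-1-[(2R,3S)-2,3-dimethyl-3,6-dihydro-2H-pyran-4-yl]propan-1-one | CC(=[N+]=[N-])C(=O)C1=CCO[C@H](C)[C@H]1C
A4 | alternative 2 | triisopropyl({3-[(3R,4S)-6,8-bis(methoxymethoxy)-3,4,5-trimethylisochroman-7-yl]prop-1-yn-1-yl}oxy)silane | CC(C)[Si](C(C)C)(C(C)C)OC#CCc1c(OCOC)c(C)c2c(c1OCOC)CO[C@H](C)[C@H]2C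
A5 | alternative 2 | (3R,4S)-7-{[(3R,4S)-6,8-bis(methoxymethoxy)-3,4,5-trimethylisochroman-7-yl]methyl}-3,4,5-trimethyl-6-(triisopropylsilyloxy)isochroman-8-ol | CC(C)[Si](C(C)C)(C(C)C)Oc1c(C)c2c(c(O)c1Cc1c(OCOC)c(C)c3c(c1OCOC)CO[C@H](C)[C@H]3C)CO[C@H](C)[C@H]2C
A6 | alternative 3 | 4,6-bis[methoxy(trimethylsilyloxy)methylidene]-3,7-bis(trimethylsilyloxy)nona-2,7-diene | COC(O[Si](C)(C)C)=C(CC(=C(OC)O[Si](C)(C)C)C(O[Si](C)(C)C)=CC)C(O[Si](C)(C)C)=CC
A7 | alternative 3 | methyl (4S,5R)-5-[(tert-butyldimethylsilyl)oxy]-4-methylhex-2-ynoate | COC(=O)C#C[C@H](C)[C@@H](C)O[Si](C)(C)C(C)(C)C
A8 | alternative 3 | dimethyl 3,3'-methylenebis{6-[(2S,3R)-3-(tert-butyldimethylsilyloxy)butan-2-yl]-2,4-dihydroxy-5-methylbenzoate} | COC(=O)c1c(O)c(Cc2c(O)c(C)c([C@H](C)[C@@H](C)O[Si](C)(C)C(C)(C)C)c(C(=O)OC)c2O)c(O)c(C)c1[C@H](C)[C@@H](C)O[Si](C)(C)C(C)(C)C
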